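Start with the rate. These are the flasks and what has been read so far.

common to all: Z 16 mM (held)
- alder: E 0.031 M (in portions, 3); run made earlier; portions every 2.5 min
- birch: E 0.80 M (in portions, 3); run made earlier; portions every 2.5 min
- Monday's: E 0.060 M (in portions, 3); the portions of E follow each other after 0.60 min, the first at the start; time 40 min
- Sunday's: E 0.40 M (in portions, 3); the portions of E follow each other after 5.0 min, the first at the start; time 40 min
- Friday's: E 0.25 M (in portions, 3); the portions of E follow each other after 2.5 min, the first at the start; time 40 min
- Tuesday's: E 0.12 M (in portions, 3); the portions of E follow each other after 4.0 min, the first at the start; time 40 min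
- Wednesday's: E 1.0 M (in portions, 3); the portions of E follow each other after 0.80 min, the first at the start; time 40 min

| run | time / min | X / % | E / % |
|---|---|---|---|
| alder | 5.00 | 0.5 | 41.5 |
| alder | 10.0 | 6.0 | 36.7 |
| alder | 15.0 | 17.3 | 17.3 |
| alder | 20.0 | 30.9 | 8.7 |
| alder | 25.0 | 43.6 | 3.5 |
| alder | 30.0 | 55.4 | 1.6 |
| birch | 2.00 | 0.1 | 30.0 |
| birch | 5.00 | 0.1 | 56.5 |
| birch | 10.0 | 1.9 | 77.9 |
| birch | 15.0 | 5.7 | 66.3 |
| birch | 20.0 | 11.7 | 55.1 |
| birch | 30.0 | 26.0 | 34.6 |

(each reading ± 0.3 percentage points)

- at the start none of Z is in solution

1. the flasks by amount of X, in percent of the E charged, highest first, at 40 min (Monday's / Sunday's / Friday's / Tuesday's / Wednesday's)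
2. the amount of X, in percent of the E charged of the flask you put first, at 40 min
3. the amount of X, in percent of the E charged of the flask you put last, at 40 min

X lags behind the loss of E: at 15.0 min in the alder run E stands at 17.3% and X at 17.3%. So ask first how fast each flask uses its E. In the alder run, once the portions are in, E falls pseudo-first-order: from 15.0 min to 30.0 min you read a constant of 0.159 min⁻¹. In the birch run, over 15.0 min to 30.0 min, E falls at 0.0169 M min⁻¹ around 0.404 M of E, which is slower than the 0.0642 M min⁻¹ that constant would give.

So treat the time per unit of E as two waits in series, one fixed and one growing as E falls. Taking the second wait off the birch rate leaves a ceiling, as read from these two runs, of 0.0230 M min⁻¹.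

Now follow Wednesday's flask. With its whole charge counted as present, its rate stands below the ceiling by a factor of 1.14, and at half its charge the factor has grown to 1.29. Added up, the slowing costs a tail of 4.37 min, which in this reckoning doesn't depend on the charge. Put the charge over twice the ceiling, add that tail, and add the interval, which is the mean wait of the portions. This gives Wednesday's half-use time, the time to use half the charge: 26.9 min.

The same sum gives Monday's 6.27 min, Tuesday's 11.0 min, Friday's 12.3 min and Sunday's 18.1 min. I take an earlier half-use time to mean more X at 40 min, so my order runs through Tuesday's, Friday's and Sunday's, with Monday's first and Wednesday's last.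

Alder's half-use time is 7.54 min. If X keeps the same shape, sliding alder's X readings later by 19.4 min puts Wednesday's at about 32.4%. Monday's would need a reading past alder's last, so I leave the top open.

The forecast gives Monday's > Tuesday's > Friday's > Sunday's > Wednesday's, with 72% and 35%, saying: “Dilute flasks convert E early, so they lead.” Its low stands above mine.

The flasks give Monday's > Tuesday's > Friday's > Sunday's > Wednesday's, with 74.7% first and 37.8% last.

    J → Q (k = 9.00 × 10⁻⁴ s⁻¹)
    Z ⇌ L, rate k2*(csat - [L]) (kL = 0.0240 s⁻¹)
    2 L → G (k = 0.0310 M⁻¹ s⁻¹)
    Q → X (k = 0.00400 s⁻¹)
    E + L → J (k = 0.170 M⁻¹ s⁻¹)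

Wednesday's half-use time of 26.9 min stands against the same flask read at 25.0 min, where E is still 52.3% of the charge, just over half. Wednesday's spacing with 0.40 M of E has a half-use time of 13.9 min, later than Friday's and earlier than Sunday's, and at 40 min it holds 61.2% X, between Sunday's 56.8% and Friday's 65.8%.

The runs are calculated with constants of no real substance; noise was put on by code.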